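**Assumptions:** enantiopure (R)-linalool and (R)-2-methylbutanoic acid are bought; C1–C15 are germacranolide locants of the target (C3 ketone, C4=C5, C15 hydroxymethyl on C4, C6 lactone oxygen, C8 ester, C10 carbinol bearing the C14 methyl, C11=C13, C12 lactone carbonyl); ten-membered 10-hydroxy-3-ketones are drawn and treated in the open keto form, as the target is.

## Retrosynthetic overview

1. The γ-lactone is closed last (O6–C12, acid) from a C6-hydroxy tert-butyl ester; its C15–OH and 4Z-enone come from a palladium-catalysed hydrative SN2′ opening (new C15–O bond) of a 5,6-epoxide flanking an exo-methylene ketone.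
2. The C6–O bond and the C6 configuration come from a C8-hydroxyl-directed epoxidation of a ten-membered cross-conjugated dienone; the C8 ester is attached after it.
3. The ten-membered carbocycle comes from ring-closing metathesis at C5=C6 of an acyclic tetraene triol.
4. The chain comes from (R)-linalool (C1–C3, C8–C10, C14; C10 stereocentre), a 2-(bromomethyl)pentadienoate (C6, C7, C11–C13; asymmetric Barbier sets C7 and C8) and 1,4-dibromobut-2-yne (C4, C5, C15).
5. Ring order: carbocycle (step 8), oxirane (step 10, opened in step 12), γ-lactone (step 12).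

## Route

Step 1
Reactants: 1 (R)-linalool
Product: 3 (3R)-3,7-dimethyloct-6-ene-1,3-diol, via B-alkyl-9-BBN adduct 2 (not isolated)
Conditions: 9-BBN (2.2 equiv), THF, 0 to 23 °C; then 3 M NaOH, 30% H2O2, 0 °C
Reagents that add atoms: hydrogen peroxide, OO
Why: Anti-Markovnikov hydroboration–oxidation in which 9-BBN adds only to the monosubstituted vinyl group, leaving the trisubstituted alkene and the chiral-pool C10 centre untouched.

Step 2
Reactants: 3 (3R)-3,7-dimethyloct-6-ene-1,3-diol
Product: 4 (3R)-3-hydroxy-3,7-dimethyloct-6-enal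
Conditions: TEMPO (10 mol %), PhI(OAc)2 (1.1 equiv), CH2Cl2, 23 °C
Reagents that add atoms: none
Why: Oxoammonium (TEMPO) oxidation takes the primary alcohol to the aldehyde without touching the tertiary alcohol or the alkene, and no stereocentre is involved.

Step 3
Reactants: 5 tert-butyl acrylate; 6 acrolein
Product: 7 tert-butyl 3-hydroxy-2-methylidenepent-4-enoate (racemic)
Conditions: DABCO (20 mol %), 1,4-dioxane/H2O (1:1), 23 °C
Reagents that add atoms: none
Why: Morita–Baylis–Hillman reaction in which the DABCO–acrylate enolate attacks the acrolein carbonyl; the racemic carbinol centre is erased in step 4.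

Step 4
Reactants: 7 tert-butyl 3-hydroxy-2-methylidenepent-4-enoate
Product: 8 tert-butyl (2Z)-2-(bromomethyl)penta-2,4-dienoate
Conditions: CBr4, PPh3, CH2Cl2, 0 °C
Reagents that add atoms: carbon tetrabromide, BrC(Br)(Br)Br
Why: Appel bromination with allylic transposition (SN2′) places bromide on the acrylate CH2 terminus and gives the thermodynamically preferred conjugated 2Z-dienoate (vinyl cis to CH2Br).

Step 5
Reactants: 4 (3R)-3-hydroxy-3,7-dimethyloct-6-enal; 8 tert-butyl (2Z)-2-(bromomethyl)penta-2,4-dienoate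
Product: 10 tert-butyl (3R,4R,6R)-3-ethenyl-4,6-dihydroxy-6,10-dimethyl-2-methylideneundec-9-enoate, via silyl ether 9 (not isolated)
Conditions: CrCl2 (10 mol %), 1,8-bis[(4S)-4-isopropyl-4,5-dihydrooxazol-2-yl]-3,6-diphenylcarbazole (12 mol %), Mn powder (2 equiv), Me3SiCl (1.2 equiv), iPr2NEt (30 mol %), THF, 23 °C; then aq. citric acid, 0 °C
Reagents that add atoms: none
Why: Catalytic asymmetric Nozaki–Hiyama–Kishi (Barbier-type) 2-(alkoxycarbonyl)allylation in which the Z-configured allylchromium adds through its vinyl-bearing γ-carbon via a chair transition state (C7/C8 syn) while the chiral chromium catalyst, not the remote C10 carbinol, selects the aldehyde face (ligand antipode chosen to give 8R and hence 7R).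

Step 6
Reactants: 10 tert-butyl (3R,4R,6R)-3-ethenyl-4,6-dihydroxy-6,10-dimethyl-2-methylideneundec-9-enoate
Product: 12 tert-butyl (3R,4R)-3-ethenyl-4-hydroxy-5-[(2R)-5-hydroxy-2-methyloxolan-2-yl]-2-methylidenepentanoate (lactol anomers), via trisubstituted epoxide 11 (not isolated)
Conditions: mCPBA (1.05 equiv), NaHCO3, CH2Cl2, 0 °C; then H5IO6 (1.2 equiv), THF/H2O, 0 °C
Reagents that add atoms: mCPBA (3-chloroperoxybenzoic acid), O=C(OO)c1cccc(Cl)c1
Why: Prilezhaev epoxidation of the only electron-rich (trisubstituted) alkene followed by periodic acid cleavage unmasks the C3 aldehyde, which closes on the C10 hydroxyl as a lactol without touching the stereocentres.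

Step 7
Reactants: 12 tert-butyl (3R,4R)-3-ethenyl-4-hydroxy-5-[(2R)-5-hydroxy-2-methyloxolan-2-yl]-2-methylidenepentanoate; 13 1,4-dibromobut-2-yne
Product: 14 tert-butyl (3R,4R,6R)-3-ethenyl-4,6,9-trihydroxy-6-methyl-2,10-dimethylidenedodec-11-enoate (C9 epimers)
Conditions: In powder (2.5 equiv), THF/H2O (1:1), 23 °C
Reagents that add atoms: none
Why: Indium-mediated Barbier-type 1,3-butadien-2-ylation in water adds the C4/C5/C15 unit to the open aldehyde form of the lactol and tolerates free hydroxyls and esters; the new C3 carbinol (both epimers) becomes a ketone in step 9.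

Step 8
Reactants: 14 tert-butyl (3R,4R,6R)-3-ethenyl-4,6,9-trihydroxy-6-methyl-2,10-dimethylidenedodec-11-enoate
Product: 15 tert-butyl 2-[(1R,2Z,8R,10R)-5,8,10-trihydroxy-8-methyl-4-methylidenecyclodec-2-en-1-yl]prop-2-enoate (C5 epimers)
Conditions: second-generation Hoveyda–Grubbs catalyst RuCl2(H2IMes)(=CH-C6H4-2-OiPr) (10 mol %), 2,6-dichloro-1,4-benzoquinone (20 mol %), toluene (0.5 mM), 80 °C
Reagents that add atoms: none
Why: Ring-closing metathesis joins the two monosubstituted vinyl groups (the 1,1-disubstituted diene and acrylate alkenes are too hindered or electron-poor) to close the ten-membered ring, the medium ring favouring the Z C5=C6 alkene, whose geometry is erased in step 12 anyway.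

Step 9
Reactants: 15 tert-butyl 2-[(1R,2Z,8R,10R)-5,8,10-trihydroxy-8-methyl-4-methylidenecyclodec-2-en-1-yl]prop-2-enoate
Product: 16 tert-butyl 2-[(1R,2Z,8R,10R)-8,10-dihydroxy-8-methyl-4-methylidene-5-oxocyclodec-2-en-1-yl]prop-2-enoate
Conditions: MnO2 (20 equiv), CH2Cl2, 23 °C
Reagents that add atoms: none
Why: Allylic alcohol oxidation with MnO2 converts only the dienylic C3 carbinol into the ketone and leaves the saturated C8 alcohol, needed free for step 10, and the tertiary C10 alcohol.

Step 10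
Reactants: 16 tert-butyl 2-[(1R,2Z,8R,10R)-8,10-dihydroxy-8-methyl-4-methylidene-5-oxocyclodec-2-en-1-yl]prop-2-enoate
Product: 17 tert-butyl 2-[(1R,2R,3R,5R,10S)-3,5-dihydroxy-5-methyl-9-methylidene-8-oxo-11-oxabicyclo[8.1.0]undecan-2-yl]prop-2-enoate
Conditions: VO(acac)2 (5 mol %), t-BuOOH (1.2 equiv, in decane), CH2Cl2, 0 °C
Reagents that add atoms: tert-butyl hydroperoxide, CC(C)(C)OO
Why: Hydroxyl-directed vanadium-catalysed epoxidation in which the C8 vanadate ester delivers oxygen to the homoallylic C5=C6 face cis to the C8–O bond, so the C6–O bond (the future lactone oxygen) is made with the target configuration while the enone and acrylate alkenes are too electron-poor to react.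

Step 11
Reactants: 17 tert-butyl 2-[(1R,2R,3R,5R,10S)-3,5-dihydroxy-5-methyl-9-methylidene-8-oxo-11-oxabicyclo[8.1.0]undecan-2-yl]prop-2-enoate; 18 (2R)-2-methylbutanoic acid
Product: 19 (1R,2R,3R,5R,10S)-2-[3-(tert-butoxy)-3-oxoprop-1-en-2-yl]-5-hydroxy-5-methyl-9-methylidene-8-oxo-11-oxabicyclo[8.1.0]undecan-3-yl (2R)-2-methylbutanoate
Conditions: N,N′-diisopropylcarbodiimide (1.5 equiv), DMAP (10 mol %), CH2Cl2, 0 °C
Reagents that add atoms: none
Why: Steglich esterification acylates the only secondary hydroxyl (C8) with retention at C8 and at the acid α-carbon; the tertiary C10 alcohol is inert and α-methylene ketones tolerate carbodiimide/DMAP acylation as Morita–Baylis–Hillman alcohols do.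

Step 12
Reactants: 19 (1R,2R,3R,5R,10S)-2-[3-(tert-butoxy)-3-oxoprop-1-en-2-yl]-5-hydroxy-5-methyl-9-methylidene-8-oxo-11-oxabicyclo[8.1.0]undecan-3-yl (2R)-2-methylbutanoate
Product: 21 (3aR,4R,6R,10Z,11aS)-6-hydroxy-10-(hydroxymethyl)-6-methyl-3-methylidene-2,9-dioxo-2,3,3a,4,5,6,7,8,9,11a-decahydrocyclodeca[b]furan-4-yl (2R)-2-methylbutanoate (CNP0130221.1), via hydroxy tert-butyl ester 20 (not isolated)
Conditions: Pd2(dba)3 (2.5 mol %), Ph2PCH2CH2PPh2 (6 mol %), H2O (20 equiv), THF, 23 °C; silica plug; then CF3CO2H/CH2Cl2 (1:9), 0 °C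
Reagents that add atoms: water, O
Why: Proposed new method: zerovalent palladium ionises the C5–O bond of the epoxide, which is allylic to the C4=C15 enone alkene, to a 2-acyl-π-allylpalladium/C6-alkoxide zwitterion, the alkoxide deprotonates water and hydroxide attacks the unhindered C15 terminus, giving the C15–OH, the conjugated C4=C5 bond (C3 and C6 held cis by the ring, hence 4Z) and the C6 carbinol with its configuration untouched under neutral conditions that suppress O8-to-O6 acyl migration, after which acid closes the γ-lactone with loss of the tert-butyl group; the closest known chemistry is the Tsuji–Trost 1,4-addition of carboxylic acids and phenols to vinyl epoxides and palladium-catalysed substitution of Morita–Baylis–Hillman carbonates, but water as the nucleophile on an α-(oxiranyl) enone has not been shown.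

## Compound list

1 | (R)-linalool, (3R)-3,7-dimethylocta-1,6-dien-3-ol | CC(C)=CCC[C@@](C)(O)C=C | starting material
2 | 9-[(3S)-3-hydroxy-3,7-dimethyloct-6-en-1-yl]-9-borabicyclo[3.3.1]nonane (same spatial arrangement at C3 as in 1; the label changes by priority) | CC(C)=CCC[C@@](C)(O)CCB1C2CCCC1CCC2 | intermediate
3 | (3R)-3,7-dimethyloct-6-ene-1,3-diol | CC(C)=CCC[C@@](C)(O)CCO | intermediate
4 | (3R)-3-hydroxy-3,7-dimethyloct-6-enal | CC(C)=CCC[C@@](C)(O)CC=O | intermediate
5 | tert-butyl acrylate | C=CC(=O)OC(C)(C)C | starting material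
6 | acrolein | C=CC=O | starting material
7 | tert-butyl 3-hydroxy-2-methylidenepent-4-enoate (racemic) | C=CC(O)C(=C)C(=O)OC(C)(C)C | intermediate
8 | tert-butyl (2Z)-2-(bromomethyl)penta-2,4-dienoate | C=C/C=C(\CBr)C(=O)OC(C)(C)C | intermediate
9 | tert-butyl (3R,4R,6R)-3-ethenyl-6-hydroxy-6,10-dimethyl-2-methylidene-4-[(trimethylsilyl)oxy]undec-9-enoate | CC(C)=CCC[C@@](C)(O)C[C@@H](O[Si](C)(C)C)[C@@H](C(=C)C(=O)OC(C)(C)C)C=C | intermediate
10 | tert-butyl (3R,4R,6R)-3-ethenyl-4,6-dihydroxy-6,10-dimethyl-2-methylideneundec-9-enoate | CC(C)=CCC[C@@](C)(O)C[C@@H](O)[C@@H](C(=C)C(=O)OC(C)(C)C)C=C | intermediate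
11 | tert-butyl (3R,4R,6R)-8-(3,3-dimethyloxiran-2-yl)-3-ethenyl-4,6-dihydroxy-6-methyl-2-methylideneoctanoate (oxirane epimers) | CC1(C)OC1CC[C@@](C)(O)C[C@@H](O)[C@@H](C(=C)C(=O)OC(C)(C)C)C=C | intermediate
12 | tert-butyl (3R,4R)-3-ethenyl-4-hydroxy-5-[(2R)-5-hydroxy-2-methyloxolan-2-yl]-2-methylidenepentanoate (lactol anomers) | OC1CC[C@@](C)(O1)C[C@@H](O)[C@@H](C(=C)C(=O)OC(C)(C)C)C=C | intermediate
13 | 1,4-dibromobut-2-yne | BrCC#CCBr | starting material
14 | tert-butyl (3R,4R,6R)-3-ethenyl-4,6,9-trihydroxy-6-methyl-2,10-dimethylidenedodec-11-enoate (C9 epimers) | C=CC(=C)C(O)CC[C@@](C)(O)C[C@@H](O)[C@@H](C(=C)C(=O)OC(C)(C)C)C=C | intermediate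
15 | tert-butyl 2-[(1R,2Z,8R,10R)-5,8,10-trihydroxy-8-methyl-4-methylidenecyclodec-2-en-1-yl]prop-2-enoate (C5 epimers) | C=C(C(=O)OC(C)(C)C)[C@H]1/C=C\C(=C)C(O)CC[C@@](C)(O)C[C@H]1O | intermediate
16 | tert-butyl 2-[(1R,2Z,8R,10R)-8,10-dihydroxy-8-methyl-4-methylidene-5-oxocyclodec-2-en-1-yl]prop-2-enoate | C=C(C(=O)OC(C)(C)C)[C@H]1/C=C\C(=C)C(=O)CC[C@@](C)(O)C[C@H]1O | intermediate
17 | tert-butyl 2-[(1R,2R,3R,5R,10S)-3,5-dihydroxy-5-methyl-9-methylidene-8-oxo-11-oxabicyclo[8.1.0]undecan-2-yl]prop-2-enoate | C=C(C(=O)OC(C)(C)C)[C@H]1[C@H]2O[C@H]2C(=C)C(=O)CC[C@@](C)(O)C[C@H]1O | intermediate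
18 | (2R)-2-methylbutanoic acid | CC[C@@H](C)C(=O)O | starting material
19 | (1R,2R,3R,5R,10S)-2-[3-(tert-butoxy)-3-oxoprop-1-en-2-yl]-5-hydroxy-5-methyl-9-methylidene-8-oxo-11-oxabicyclo[8.1.0]undecan-3-yl (2R)-2-methylbutanoate | C=C(C(=O)OC(C)(C)C)[C@H]1[C@H]2O[C@H]2C(=C)C(=O)CC[C@@](C)(O)C[C@H]1OC(=O)[C@H](C)CC | intermediate
20 | tert-butyl 2-[(1S,2S,3Z,8R,10R)-2,8-dihydroxy-4-(hydroxymethyl)-8-methyl-10-{[(2R)-2-methylbutanoyl]oxy}-5-oxocyclodec-3-en-1-yl]prop-2-enoate | C=C(C(=O)OC(C)(C)C)[C@H]1[C@@H](O)/C=C(/CO)C(=O)CC[C@@](C)(O)C[C@H]1OC(=O)[C@H](C)CC | intermediate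
21 | (3aR,4R,6R,10Z,11aS)-6-hydroxy-10-(hydroxymethyl)-6-methyl-3-methylidene-2,9-dioxo-2,3,3a,4,5,6,7,8,9,11a-decahydrocyclodeca[b]furan-4-yl (2R)-2-methylbutanoate | C=C1C(=O)O[C@H]2/C=C(/CO)C(=O)CC[C@@](C)(O)C[C@@H](OC(=O)[C@H](C)CC)[C@@H]12 | target

## Step count and risk

Total steps: 12. Longest linear sequence: 10 (steps 1, 2, 5–12; steps 3 and 4 make bromide 8).

Three steps most likely to fail:

(a) Step 8, the metathesis closure of an unconstrained ten-membered ring on a free triol (oligomerisation or alkene isomerisation). The fallback sets out from 14 and comes back at 16. MnO2 oxidation of 14 gives the acyclic dienone F1, which is trapped at once with MeOH/PPTS as the 3,10-bridged methyl ketal F2 (anomers interconvert; only the one with both arms cis on the oxolane cyclises). Ring-closing metathesis then has to close only a nine-membered oxa-bridged ring, giving the bicyclic ketal F3, and aqueous acetic acid hydrolyses the ketal to 16. The ring is thus templated by the transannular ketal instead of being closed freely, and step 9 is absorbed.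

(b) Step 10, the directed epoxidation. The C5=C6 alkene is deactivated by conjugation, and any 3,10-hemiketal form of 16 carries an allylic hydroxyl that could steer a second epoxidation to C4=C15. The fallback sets out from 16 and comes back at 20, which is lactonised to 21 with CF3CO2H as in step 12. It makes both epoxides on purpose. Nucleophilic (Weitz–Scheffer) epoxidation of the enone with t-BuOOH/DBU gives the spiro-epoxy ketone F4. VO(acac)2/t-BuOOH then epoxidises the now isolated C5=C6 alkene under C8–OH direction to the bis-epoxide F5, and Steglich acylation with 18 gives the bis-epoxy ester F6. SmI2 (2.1 equiv, THF, −78 to 0 °C) cleaves the α,β-epoxy ketone reductively to a samarium enolate carrying the C15 alkoxide, and this enolate expels the 5,6-epoxide oxygen by β-elimination to give 20.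

(c) Step 12, the new hydrative opening. Water may be too weak a nucleophile, so the zwitterion could isomerise instead, or the 4E isomer could form. The fallback uses known chemistry, sets out from 19 and comes back at 21. The zerovalent-palladium-catalysed Tsuji–Trost 1,4-addition of 4-methoxyphenol to the vinyl epoxide (Pd2(dba)3, Ph2PCH2CH2PPh2, THF) gives the C15 4-methoxyphenyl ether F7. CF3CO2H closes the lactone to the aryl ether lactone F8, and (NH4)2Ce(NO3)6 in MeCN/H2O at 0 °C removes the aryl group to give 21.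

## Further compounds

F1 | step 8 | tert-butyl (3R,4R,6R)-3-ethenyl-4,6-dihydroxy-6-methyl-2,10-dimethylidene-9-oxododec-11-enoate (acyclic dienone) | C=CC(=C)C(=O)CC[C@@](C)(O)C[C@@H](O)[C@@H](C(=C)C(=O)OC(C)(C)C)C=C
F2 | step 8 | tert-butyl (3R,4R)-5-[(2R)-5-(buta-1,3-dien-2-yl)-5-methoxy-2-methyloxolan-2-yl]-3-ethenyl-4-hydroxy-2-methylidenepentanoate (anomers) | C=CC(=C)C1(OC)CC[C@@](C)(O1)C[C@@H](O)[C@@H](C(=C)C(=O)OC(C)(C)C)C=C
F3 | step 8 | tert-butyl 2-[(3Z,5R,6R,8R)-6-hydroxy-1-methoxy-8-methyl-2-methylidene-11-oxabicyclo[6.2.1]undec-3-en-5-yl]prop-2-enoate | C=C(C(=O)OC(C)(C)C)[C@H]1/C=C\C(=C)C2(OC)CC[C@@](C)(O2)C[C@H]1O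
F4 | step 10 | tert-butyl 2-[(4Z,6R,7R,9R)-7,9-dihydroxy-9-methyl-12-oxo-1-oxaspiro[2.9]dodec-4-en-6-yl]prop-2-enoate (spiro-carbon epimers) | C=C(C(=O)OC(C)(C)C)[C@H]1/C=C\C2(CO2)C(=O)CC[C@@](C)(O)C[C@H]1O
F5 | step 10 | 17 with the C4=C15 alkene replaced by a spiro-oxirane (4,15:5,6-bis-epoxide; 5,6-epoxide cis to the C8 hydroxyl; C4 epimers) | C=C(C(=O)OC(C)(C)C)[C@H]1[C@H]2O[C@H]2C3(CO3)C(=O)CC[C@@](C)(O)C[C@H]1O
F6 | step 10 | C8 (2R)-2-methylbutanoate of the 4,15:5,6-bis-epoxide F5 | C=C(C(=O)OC(C)(C)C)[C@H]1[C@H]2O[C@H]2C3(CO3)C(=O)CC[C@@](C)(O)C[C@H]1OC(=O)[C@H](C)CC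
F7 | step 12 | 20 with the C15 hydroxyl as its 4-methoxyphenyl ether | C=C(C(=O)OC(C)(C)C)[C@H]1[C@@H](O)/C=C(/COc2ccc(OC)cc2)C(=O)CC[C@@](C)(O)C[C@H]1OC(=O)[C@H](C)CC
F8 | step 12 | 21 with the C15 hydroxyl as its 4-methoxyphenyl ether | C=C1C(=O)O[C@H]2/C=C(/COc3ccc(OC)cc3)C(=O)CC[C@@](C)(O)C[C@@H](OC(=O)[C@H](C)CC)[C@@H]12
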